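**The vessel.** A stirred vessel holds starting material while reagent runs in steadily without change of volume. Reagent is the limiting reagent by charge.

| setting | Saturday's | Tuesday's | flask |
|---|---|---|---|
| starting material | 0.10 M | 0.050 M | 0.10 M |
| reagent | 0.060 M (fed, over 80 s) | 0.060 M (fed, over 80 s) | 0.0600 M (fed, over 80 s) |
| remark | the very flask that is asked about, followed so far | run made earlier |  |
| time |  |  | 2.0 min |

| run | time / s | target / % | intermediate / % |
|---|---|---|---|
| Saturday's | 10.0 | 0 | 2 |
| Saturday's | 12.0 | 0 | 3 |
| Saturday's | 20.0 | 2 | 8 |
| Saturday's | 25.0 | 2 | 12 |
| Saturday's | 30.0 | 1 | 11 |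
| Saturday's | 40.0 | 4 | 18 |
| Tuesday's | 10.0 | 0 | 4 |
| Tuesday's | 15.0 | 0 | 4 |
| Tuesday's | 25.0 | 3 | 13 |
| Tuesday's | 30.0 | 2 | 18 |
| Tuesday's | 40.0 | 2 | 27 |
| Tuesday's | 50.0 | 2 | 34 |

(standard deviation of a reading: 1.5 percentage points)

- the earlier runs were read with a standard deviation of 1.5 percentage points
- on the list of suspects stand: starting material + reagent <-> intermediate; intermediate <-> target + by-product; starting material + by-product -> side product

- concentration of target at 2.0 min, in M
- concentration of intermediate at 2.0 min, in M
- concentration of starting material at 2.0 min, in M
- concentration of reagent at 2.0 min, in M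

**Fastest rung.** From Saturday's reading at 40.0 s I take c(reagent) as fed minus formed, 0.00800 M. Divided by the feed rate, this gives a hold-up time of 10.7 s, shorter than the feed of 80 s. So up to that reading in Saturday's flask reagent is taken up soon after it arrives.

**Slowest rung.** Target stands close to the scatter of 1.5 percentage points. Setting it against the intermediate present so far, I read a time from intermediate to target of 90.0 s on Saturday's run and 425 s on Tuesday's. Both are longer than the feed, so in Saturday's flask intermediate piles up and target trails.

**The ratio.** I follow the stall ratio, c(intermediate) divided by c(starting material) times c(reagent), the reaction quotient of the first step. Saturday's reading at 40.0 s gives 28.8 M⁻¹. On Tuesday's run my reading of it climbs from 18.0 M⁻¹ at 30.0 s to 27.2 M⁻¹ at 50.0 s. I expect control to pass from the feed to the way back where this ratio meets the step's equilibrium constant, and these readings suggest a rough floor for that constant.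

**My reckoning.** Counting what has formed as intermediate, a ratio of 28.8 M⁻¹ on Saturday's charges belongs to c(reagent) = 0.0216 M. The ratio climbs on Tuesday's run, so for Saturday's flask I commit to less reagent than that at 2.0 min.

**The forecast** gives 0.016 M target, 0.038 M intermediate, 0.041 M starting material and 0.004 M reagent, with “no clear sign of reversal so far”.

**The result.** Saturday's flask gives 0.0158 M target, 0.0339 M intermediate, 0.0485 M starting material and 0.0103 M reagent.

    starting material + reagent ⇌ intermediate (K = 74.0 M⁻¹, k = 1.10 M⁻¹ s⁻¹)
    intermediate ⇌ target + by-product (K = 0.300 M, k = 0.00560 s⁻¹)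
    starting material + by-product → side product (k = 0.0520 M⁻¹ s⁻¹)

**The way back.** Saturday's c(reagent) ends below my figure, and its stall ratio now stands at 67.6 M⁻¹, just under K1 of 74 M⁻¹. The neighbour charged with 0.24 M of reagent holds 0.00549 M starting material and 0.146 M reagent, yet its ratio is 72.5 M⁻¹. Target in Saturday's flask stands at 0.0158 M partly through the gradual adding of reagent and the length of the run: the same charge given at once gives 0.0226 M, and the run left until 20.0 min gives 0.0521 M.

Readings and results were generated by integration with made-up constants; scatter was added.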